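The quinone ring is cut into a mirror-symmetric four-carbon unit, C2'–C5' (O=C–C(OMe)=C(OMe)–C=O), and the two-carbon unit C1'–C6', whose C1' carries C3 of the chroman ring. This maps onto dimethyl squarate and a terminal alkyne. In one operation a trivalent-cobalt dimethoxymaleoyl metallacycle inserts the alkyne and reductively eliminates, forming C1'–C2' and C6'–C5' and closing the quinone ring at its final oxidation level without touching the C3 stereocentre. The precursors are the dimethylglyoxime/pyridine maleoylcobalt complex derived from dimethyl squarate and (S)-3-ethynyl-6,7,8-trimethoxychroman, whose stereocentre comes from asymmetric hydrogenation of a chromene-3-carboxylic acid. The remaining methoxy group at C6' is added afterwards by epoxidation, isomerisation and O-methylation.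

Key step: step 10

Remarks on the chemistry
- Quinone numbering: C1' bears chroman C3, C2' and C5' are the carbonyl carbons, C3' and C4' carry OMe, C6' is the position methoxylated last.
- 2,3,4-Trimethoxybenzaldehyde is not a salicylaldehyde, and simple O-demethylation would lead to a 7,8-dimethoxychroman; it is therefore converted by Baeyer–Villiger oxidation and ortho-formylation into 2-hydroxy-3,4,5-trimethoxybenzaldehyde, the aldehyde that maps onto the 6,7,8-trimethoxychroman.
- The chromene is built with acrylonitrile instead of an acrylate ester, which avoids coumarin formation; the nitrile is hydrolysed to the acid.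
- The bis(triphenylphosphine) maleoylcobalt complex is prepared, then exchanged into its dimethylglyoxime/pyridine analogue before the annulation, so that neither a silver salt nor free triphenylphosphine (which adds to quinones) is present in the key step.
- The C3 descriptor alternates between R and S along the route only through CIP priority changes; the spatial arrangement set in step 5 is kept throughout.
- The ligand antipode in step 5 is assigned by analogy and is to be confirmed by chiral HPLC on the first run.

Step 1
Reactants: 1 2,3,4-trimethoxybenzaldehyde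
Product: 3 2,3,4-trimethoxyphenol, via 2,3,4-trimethoxyphenyl formate 2 (not isolated)
Conditions: mCPBA, CH2Cl2, 0 °C to rt; then MeOH, HCl (cat.), rt
Reagents that add atoms: mCPBA, O=C(OO)c1cccc(Cl)c1
Why: Baeyer–Villiger oxidation of an aldehyde carrying ortho- and para-methoxy donors proceeds with aryl migration to the formate, which is methanolysed in the same flask (Dakin-type sequence).

Step 2
Reactants: 3 2,3,4-trimethoxyphenol
Product: 4 2-hydroxy-3,4,5-trimethoxybenzaldehyde
Conditions: MgCl2, Et3N, (CH2O)n, MeCN, reflux; aq. HCl work-up
Reagents that add atoms: paraformaldehyde (as formaldehyde), C=O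
Why: Magnesium-phenoxide-directed (Casnati–Skattebøl) formylation delivers formaldehyde only ortho to OH, the single free ortho carbon being C6, and a second formaldehyde oxidises the benzylic alkoxide by hydride transfer.

Step 3
Reactants: 4 2-hydroxy-3,4,5-trimethoxybenzaldehyde; 5 acrylonitrile
Product: 6 6,7,8-trimethoxy-2H-chromene-3-carbonitrile
Conditions: DABCO (0.3 equiv), neat acrylonitrile, 80 °C
Reagents that add atoms: none
Why: DABCO-mediated Baylis–Hillman-type addition of acrylonitrile to the aldehyde, oxa-Michael closure by the phenoxide and loss of water give the 2H-chromene, a standard annulation of salicylaldehydes.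

Step 4
Reactants: 6 6,7,8-trimethoxy-2H-chromene-3-carbonitrile
Product: 7 6,7,8-trimethoxy-2H-chromene-3-carboxylic acid
Conditions: 10% aq. NaOH, reflux; then aq. HCl
Reagents that add atoms: sodium hydroxide, [Na+].[OH-]; water, O
Why: Alkaline hydrolysis of the conjugated nitrile to the carboxylate is standard, and the aryl methyl ethers and the 2H-chromene tolerate hot aqueous hydroxide.

Step 5
Reactants: 7 6,7,8-trimethoxy-2H-chromene-3-carboxylic acid
Product: 8 (3R)-6,7,8-trimethoxychroman-3-carboxylic acid
Conditions: H2 (5 bar), Ru(OAc)2[(S)-H8-BINAP] (1 mol %), MeOH, rt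
Reagents that add atoms: none
Why: Carboxylate-directed Noyori-type asymmetric hydrogenation of a trisubstituted α,β-unsaturated acid at divalent ruthenium sets C3 by ligand-controlled face selection, the (S)-ligand being expected to give the (R)-acid by analogy with (E)-2-methylbut-2-enoic acid (the antipodal ligand is used if the first run shows the opposite sense).

Step 6
Reactants: 8 (3R)-6,7,8-trimethoxychroman-3-carboxylic acid
Product: 9 (3R)-N-methoxy-N-methyl-6,7,8-trimethoxychroman-3-carboxamide
Conditions: MeNHOMe·HCl, EDC·HCl, HOBt (cat.), N-methylmorpholine, CH2Cl2, 0 °C to rt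
Reagents that add atoms: N,O-dimethylhydroxylamine hydrochloride, CNOC.Cl
Why: Carbodiimide amidation gives the Weinreb amide, and an α-alkyl acid without an N-acyl group has no oxazolone pathway, so C3 should not epimerise.

Step 7
Reactants: 9 (3R)-N-methoxy-N-methyl-6,7,8-trimethoxychroman-3-carboxamide; 10 dimethyl (1-diazo-2-oxopropyl)phosphonate
Product: 12 (3S)-3-ethynyl-6,7,8-trimethoxychroman, via chroman-3-carbaldehyde 11 (not isolated)
Conditions: i-Bu2AlH, CH2Cl2, −78 °C; then MeOH, K2CO3, 10, −78 °C to rt
Reagents that add atoms: none
Why: The chelated aluminium hemiaminal holds the aldehyde oxidation level until the methanol quench releases the aldehyde directly into Seyferth–Gilbert homologation with the Ohira–Bestmann reagent (Horner–Wadsworth–Emmons addition, loss of N2, 1,2-hydrogen shift), which at low temperature should outrun enolisation so that the C3 arrangement is carried over.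

Step 8
Reactants: 13 dimethyl squarate; 14 ClCo(PPh3)3
Product: 15 chlorobis(triphenylphosphine)(2,3-dimethoxymaleoyl)cobalt
Conditions: PhCl, rt to 50 °C, N2
Reagents that add atoms: none
Why: Oxidative addition of the 16-electron monovalent cobalt centre into the strained acyl–acyl bond of the cyclobutenedione, with loss of one phosphine, gives the five-membered trivalent-cobalt metallacycle, the established entry to maleoylcobalt complexes.

Step 9
Reactants: 15 chlorobis(triphenylphosphine)(2,3-dimethoxymaleoyl)cobalt
Product: 16 chloro(dimethylglyoxime)(pyridine)(2,3-dimethoxymaleoyl)cobalt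
Conditions: dimethylglyoxime, pyridine, rt; precipitation with water
Reagents that add atoms: dimethylglyoxime, CC(=NO)C(C)=NO; pyridine, c1ccncc1
Why: Ligand substitution at trivalent cobalt by the chelating dioxime and pyridine displaces both phosphines and gives an octahedral, air-stable metallacycle that precipitates free of triphenylphosphine and reacts with alkynes under mild Lewis-acid assistance.

Step 10
Reactants: 16 chloro(dimethylglyoxime)(pyridine)(2,3-dimethoxymaleoyl)cobalt; 12 (3S)-3-ethynyl-6,7,8-trimethoxychroman
Product: 17 2,3-dimethoxy-5-[(3S)-6,7,8-trimethoxychroman-3-yl]-1,4-benzoquinone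
Conditions: 16 (1.3 equiv), CoCl2·6H2O (1 equiv), ClCH2CH2Cl, 70 °C, N2; air on work-up
Reagents that add atoms: none
Why: The Lewis acid labilises chloride or pyridine on the octahedral trivalent cobalt so that the alkyne coordinates cis to an acyl carbon; migratory insertion into one Co–C(O) bond gives a seven-membered cobaltacycle, and C(acyl)–C(vinyl) reductive elimination releases the quinone at its final oxidation level. The closest known reaction type is the benzoquinone synthesis from maleoylcobalt metallacycles and alkynes, terminal ones included. The quinone ring is closed by this insertion/reductive-elimination pair, a formal [4+2] union of the C2'–C5' unit with the two alkyne carbons that makes C1'–C2' and C6'–C5'. No stereocentre is created, and C3 keeps its configuration because no base is present and its C–H bond is not engaged. Regiochemistry needs no control, since the dimethoxymaleoyl unit is mirror-symmetric and either insertion orientation gives the same quinone. The selectivity that matters is 1:1 annulation over alkyne oligomerisation, secured by using the preformed stoichiometric metallacycle in slight excess so that no free low-valent cobalt is present at the start.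

Step 11
Reactants: 17 2,3-dimethoxy-5-[(3S)-6,7,8-trimethoxychroman-3-yl]-1,4-benzoquinone
Product: 19 2-hydroxy-5,6-dimethoxy-3-[(3S)-6,7,8-trimethoxychroman-3-yl]-1,4-benzoquinone, via quinone epoxide 18 (not isolated)
Conditions: 30% H2O2, Na2CO3, dioxane/H2O, 0 °C; extractive work-up; then conc. H2SO4, 0 °C, short contact, ice quench
Reagents that add atoms: hydrogen peroxide, OO
Why: Weitz–Scheffer nucleophilic epoxidation attacks the non-oxygenated, more electrophilic C1'=C6' bond, and acid-induced opening and dehydration of the epoxy diketone (the classical quinone oxide to hydroxyquinone isomerisation) places OH on C6', both epoxide diastereomers converging and C3 staying untouched.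

Step 12
Reactants: 19 2-hydroxy-5,6-dimethoxy-3-[(3S)-6,7,8-trimethoxychroman-3-yl]-1,4-benzoquinone
Product: 20 2,3,5-trimethoxy-6-[(3S)-6,7,8-trimethoxychroman-3-yl]-1,4-benzoquinone (CNP0344638.1)
Conditions: TMSCHN2, MeOH/PhMe, 0 °C to rt
Reagents that add atoms: trimethylsilyldiazomethane, C[Si](C)(C)C=[N+]=[N-]
Why: The hydroxyquinone is a vinylogous carboxylic acid that protonates the diazoalkane and is O-methylated as in a diazomethane esterification, a neutral process that cannot enolise toward C3 and that would also re-methylate any quinone OH uncovered by earlier demethylation.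

Compound list
1 | 2,3,4-trimethoxybenzaldehyde | COc1ccc(C=O)c(OC)c1OC | starting material
2 | 2,3,4-trimethoxyphenyl formate | COc1ccc(OC=O)c(OC)c1OC | intermediate (not isolated)
3 | 2,3,4-trimethoxyphenol | COc1ccc(O)c(OC)c1OC | intermediate
4 | 2-hydroxy-3,4,5-trimethoxybenzaldehyde | COc1cc(C=O)c(O)c(OC)c1OC | intermediate
5 | acrylonitrile | C=CC#N | starting material
6 | 6,7,8-trimethoxy-2H-chromene-3-carbonitrile | N#CC1=Cc2cc(OC)c(OC)c(OC)c2OC1 | intermediate
7 | 6,7,8-trimethoxy-2H-chromene-3-carboxylic acid | OC(=O)C1=Cc2cc(OC)c(OC)c(OC)c2OC1 | intermediate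
8 | (3R)-6,7,8-trimethoxychroman-3-carboxylic acid | OC(=O)[C@H]1COc2c(cc(OC)c(OC)c2OC)C1 | intermediate
9 | (3R)-N-methoxy-N-methyl-6,7,8-trimethoxychroman-3-carboxamide | CON(C)C(=O)[C@H]1COc2c(cc(OC)c(OC)c2OC)C1 | intermediate
10 | dimethyl (1-diazo-2-oxopropyl)phosphonate | COP(=O)(OC)C(=[N+]=[N-])C(C)=O | starting material
11 | (3R)-6,7,8-trimethoxychroman-3-carbaldehyde | O=C[C@H]1COc2c(cc(OC)c(OC)c2OC)C1 | intermediate (not isolated)
12 | (3S)-3-ethynyl-6,7,8-trimethoxychroman | C#C[C@H]1COc2c(cc(OC)c(OC)c2OC)C1 | intermediate
13 | dimethyl squarate (3,4-dimethoxycyclobut-3-ene-1,2-dione) | COC1=C(OC)C(=O)C1=O | starting material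
14 | ClCo(PPh3)3, chlorotris(triphenylphosphine)cobalt (monovalent cobalt) | Cl[Co-3]([P+](c1ccccc1)(c1ccccc1)c1ccccc1)([P+](c1ccccc1)(c1ccccc1)c1ccccc1)[P+](c1ccccc1)(c1ccccc1)c1ccccc1 | starting material
15 | chlorobis(triphenylphosphine)(2,3-dimethoxymaleoyl)cobalt (trivalent cobalt) | COC1=C(OC)C(=O)[Co-2](Cl)([P+](c2ccccc2)(c2ccccc2)c2ccccc2)([P+](c2ccccc2)(c2ccccc2)c2ccccc2)C1=O | intermediate
16 | chloro(dimethylglyoxime)(pyridine)(2,3-dimethoxymaleoyl)cobalt (trivalent cobalt) | COC1=C(OC)C(=O)[Co-3]2(Cl)([n+]3ccccc3)([N+](O)=C(C)C(C)=[N+]2O)C1=O | intermediate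
17 | 2,3-dimethoxy-5-[(3S)-6,7,8-trimethoxychroman-3-yl]-1,4-benzoquinone | COC1=C(OC)C(=O)C([C@H]2COc3c(cc(OC)c(OC)c3OC)C2)=CC1=O | intermediate
18 | 3,4-dimethoxy-1-[(3R)-6,7,8-trimethoxychroman-3-yl]-7-oxabicyclo[4.1.0]hept-3-ene-2,5-dione (both cis-epoxide diastereomers) | COC1=C(OC)C(=O)C2(OC2C1=O)[C@H]3COc4c(cc(OC)c(OC)c4OC)C3 | intermediate (not isolated)
19 | 2-hydroxy-5,6-dimethoxy-3-[(3S)-6,7,8-trimethoxychroman-3-yl]-1,4-benzoquinone | COC1=C(OC)C(=O)C([C@H]2COc3c(cc(OC)c(OC)c3OC)C2)=C(O)C1=O | intermediate
20 | 2,3,5-trimethoxy-6-[(3S)-6,7,8-trimethoxychroman-3-yl]-1,4-benzoquinone | COC1=C(OC)C(=O)C([C@H]2COc3c(cc(OC)c(OC)c3OC)C2)=C(OC)C1=O | target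

Total step count: 12.
Longest linear sequence: 10 steps (steps 1–7, then 10, 11 and 12); the cobalt branch (steps 8 and 9) joins at step 10.

Steps most likely to fail

Step 10. Insertion of the alkyne into the electron-rich dialkoxy metallacycle may be slow, so that alkyne oligomerisation or decomposition of the complex competes. The same fallback also covers a failed cobalt insertion in step 8. It sets out from 12 and 13 and uses squarate ring-expansion chemistry instead of cobalt. Alkyne 12 is deprotonated with n-BuLi (THF, −78 °C) and added to one carbonyl of dimethyl squarate 13, giving 4-hydroxy-2,3-dimethoxy-4-{[(3S)-6,7,8-trimethoxychroman-3-yl]ethynyl}cyclobut-2-en-1-one F1. Thermolysis in refluxing p-xylene (Moore rearrangement) opens the ring to the alkynyl vinylketene, which closes to the six-membered diradical and transfers hydrogen. For an alkyl-substituted alkyne this should give the 5-alkyl-2,3-dimethoxyquinone. The route is rejoined at 17.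

Step 11. Hydroperoxide or hydroxide may displace a quinone methoxy group, base may erode C3 through quinone-methide tautomerisation, and the sulfuric acid stage may sulfonate the electron-rich chroman arene. The fallback sets out from 17 and uses Thiele–Winter acetoxylation (Ac2O, BF3·OEt2 cat., rt), which adds acetate at the only free quinone position and gives 5,6-dimethoxy-3-[(3S)-6,7,8-trimethoxychroman-3-yl]benzene-1,2,4-triyl triacetate F2. Methanolysis (K2CO3, MeOH, N2) gives 5,6-dimethoxy-3-[(3S)-6,7,8-trimethoxychroman-3-yl]benzene-1,2,4-triol F3, which autoxidises on exposure to air. The route is rejoined at 19.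

Step 7. Enolisation of the α-branched aldehyde in carbonate/methanol may erode the C3 configuration, or the amide may be over-reduced to the alcohol. The fallback sets out from 9 and keeps the aldehyde away from base. Amide 9 is reduced with i-Bu2AlH at −78 °C and the aldehyde 11 is isolated cold after a neutral Rochelle-salt work-up. Corey–Fuchs olefination (CBr4, PPh3, CH2Cl2, 0 °C) gives (3S)-3-(2,2-dibromovinyl)-6,7,8-trimethoxychroman F4. Treatment with n-BuLi (2.2 equiv, THF, −78 °C) induces Fritsch–Buttenberg–Wiechell rearrangement to the lithium acetylide, which is protonated on work-up. The route is rejoined at 12.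

Further compounds
F1 | step 10 | 4-hydroxy-2,3-dimethoxy-4-{[(3S)-6,7,8-trimethoxychroman-3-yl]ethynyl}cyclobut-2-en-1-one | COC1=C(OC)C(O)(C#C[C@H]2COc3c(cc(OC)c(OC)c3OC)C2)C1=O
F2 | step 11 | 5,6-dimethoxy-3-[(3S)-6,7,8-trimethoxychroman-3-yl]benzene-1,2,4-triyl triacetate | COc1c(OC)c(OC(C)=O)c(OC(C)=O)c([C@H]2COc3c(cc(OC)c(OC)c3OC)C2)c1OC(C)=O
F3 | step 11 | 5,6-dimethoxy-3-[(3S)-6,7,8-trimethoxychroman-3-yl]benzene-1,2,4-triol | COc1c(OC)c(O)c(O)c([C@H]2COc3c(cc(OC)c(OC)c3OC)C2)c1O
F4 | step 7 | (3S)-3-(2,2-dibromovinyl)-6,7,8-trimethoxychroman | BrC(Br)=C[C@H]1COc2c(cc(OC)c(OC)c2OC)C1
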